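The 18-membered ring is closed at the bond between the benzylic CH2 and C3 of ring D (the meta-phenylene). That CH2 is alpha to the carbinol carbon on ring A, so at the ketone oxidation level it is an enolate carbon: the closure becomes an intramolecular palladium-catalysed ketone α-arylation, joining the methyl ketone on ring A to the C–Cl carbon of ring D, which sits meta to the diaryl ether oxygen. The precursor is a linear tris-ether with an acetophenone at one end and a 3-chlorophenyl ether at the other. The macrocyclic deoxybenzoin is then demethylated, and the (S)-carbinol is set last by Noyori transfer hydrogenation.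

Key step: step 8

Ring labels used below: ring A = trioxygenated ring (C1 bears the carbonyl or carbinol carbon, C3 the ether oxygen to ring B, C4 and C5 the other two oxygens); ring B = 1,4-phenylene (O at C1, CH2CH2 at C4); ring C = ring with CH2CH2 at C1, the ether oxygen to ring D at C2 and an oxygen at C3; ring D = 1,3-phenylene (O at C1, Cl or CH2 at C3).

Step 1
Reactants: 1 3-chlorophenol; 2 2-fluoro-3-methoxybenzaldehyde
Product: 3 2-(3-chlorophenoxy)-3-methoxybenzaldehyde
Conditions: K2CO3, DMF, 120 °C
Reagents that add atoms: none
Why: Nucleophilic aromatic substitution (SNAr), in which the ortho formyl group stabilises the Meisenheimer intermediate so that the phenol, deprotonated by K2CO3, displaces fluoride while the aryl chloride stays inert.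

Step 2
Reactants: 4 4-hydroxybenzyl alcohol
Product: 5 (4-hydroxybenzyl)triphenylphosphonium bromide
Conditions: PPh3·HBr, MeCN, reflux
Reagents that add atoms: triphenylphosphine hydrobromide, [Br-].c1ccc(cc1)[PH+](c1ccccc1)c1ccccc1
Why: Direct phosphonium salt formation from a benzylic alcohol and PPh3·HBr, in which the para-hydroxyl makes the benzylic C–O bond easy to ionise under HBr and triphenylphosphine captures the benzylic electrophile.

Step 3
Reactants: 5 (4-hydroxybenzyl)triphenylphosphonium bromide; 3 2-(3-chlorophenoxy)-3-methoxybenzaldehyde
Product: 7 4-{2-[2-(3-chlorophenoxy)-3-methoxyphenyl]ethenyl}phenol (expected as an E/Z mixture), via potassium phenoxide ylide 6 (not isolated)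
Conditions: KOtBu (2.2 equiv), THF, 0 °C; then 3, 0 °C to rt; 1 M HCl work-up
Reagents that add atoms: none
Why: Wittig olefination, in which two equivalents of base give the phenoxide-bearing benzylic ylide 6 that adds to the aldehyde, and the alkene geometry does not matter because step 4 removes the double bond.

Step 4
Reactants: 7 4-{2-[2-(3-chlorophenoxy)-3-methoxyphenyl]ethenyl}phenol
Product: 8 4-{2-[2-(3-chlorophenoxy)-3-methoxyphenyl]ethyl}phenol
Conditions: TsNHNH2, NaOAc, THF/H2O, reflux
Reagents that add atoms: none
Why: Diimide reduction, in which diimide released from tosylhydrazide transfers two hydrogens to the stilbene double bond in a concerted syn fashion and leaves the aryl chloride, which hydrogenation over palladium could cleave.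

Step 5
Reactants: 9 acetovanillone [1-(4-hydroxy-3-methoxyphenyl)ethanone]
Product: 10 1-(3-bromo-4-hydroxy-5-methoxyphenyl)ethanone
Conditions: Br2 (1.0 equiv), NaOAc, AcOH, rt
Reagents that add atoms: bromine, BrBr
Why: Electrophilic aromatic bromination directed to the free position ortho to the phenol (the para position carries the acetyl group), with acetate buffering the acid so that the ketone is not brominated at its methyl group.

Step 6
Reactants: 10 1-(3-bromo-4-hydroxy-5-methoxyphenyl)ethanone
Product: 11 1-(3-bromo-4,5-dimethoxyphenyl)ethanone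
Conditions: MeI, K2CO3, DMF, rt
Reagents that add atoms: iodomethane, CI
Why: Williamson O-methylation of the phenol, with K2CO3 too weak a base to enolise the aryl methyl ketone, so that C-methylation is not expected.

Step 7
Reactants: 8 4-{2-[2-(3-chlorophenoxy)-3-methoxyphenyl]ethyl}phenol; 11 1-(3-bromo-4,5-dimethoxyphenyl)ethanone
Product: 12 1-[3-(4-{2-[2-(3-chlorophenoxy)-3-methoxyphenyl]ethyl}phenoxy)-4,5-dimethoxyphenyl]ethanone
Conditions: CuI (10 mol%), N,N-dimethylglycine hydrochloride (30 mol%), Cs2CO3, 1,4-dioxane, 100 °C
Reagents that add atoms: none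
Why: Ullmann-type copper-catalysed diaryl ether synthesis, in which the aryl bromide of 11 couples with the unhindered phenol while the aryl chloride of 8 is inert to copper at this temperature, which fixes the chemoselectivity.

Step 8
Reactants: 12 1-[3-(4-{2-[2-(3-chlorophenoxy)-3-methoxyphenyl]ethyl}phenoxy)-4,5-dimethoxyphenyl]ethanone
Product: 14 macrocyclic trimethyl ether ketone (18-membered deoxybenzoin), via sodium enolate 13 (not isolated)
Conditions: Pd2(dba)3 (5 mol%), XPhos (12 mol%), NaOtBu (2.5 equiv), toluene, 100 °C, slow addition of 12 (final 2 mM)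
Reagents that add atoms: none
Why: Intramolecular Buchwald–Hartwig–Miura ketone α-arylation: XPhos-ligated zerovalent palladium inserts into the C–Cl bond at C3 of ring D, the sodium enolate 13 of the ring A methyl ketone replaces chloride on palladium, and C–C reductive elimination from the arylpalladium enolate forms the aryl–CH2 bond. The closest known reaction type is the intermolecular mono-α-arylation of acetophenones with aryl chlorides under biarylphosphine–palladium catalysis. The single ring closed is the 18-membered macrocycle, by end-to-end C(sp2)–C(sp3) coupling through a large palladacycle, so no small-ring (Baldwin) constraint applies. No stereocenter is formed; the new CH2 lies next to the ketone whose reduction in step 10 sets the configuration. The step needs ring closure to outrun oligomerisation and only one arylation: slow addition keeps the enolate dilute, and the substrate offers one enolisable methyl group and one aryl halide, whose position meta to the ether oxygen fixes the site on ring D.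

Step 9
Reactants: 14 macrocyclic trimethyl ether ketone
Product: 15 macrocyclic triphenol ketone
Conditions: BBr3 (9 equiv), CH2Cl2, −78 °C to rt; then MeOH, H2O
Reagents that add atoms: none
Why: BBr3 ether cleavage (Lewis acid complexation, then bromide attack on methyl) removes the three aryl methyl ethers while the diaryl ethers and the aryl ketone persist, and it is placed before the reduction because a benzylic carbinol para to a phenol would not survive BBr3.

Step 10
Reactants: 15 macrocyclic triphenol ketone
Product: 16 target (S)-carbinol
Conditions: RuCl[(S,S)-TsDPEN](p-cymene) (3 mol%), HCO2H/Et3N (5:2), DMF, 30 °C, argon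
Reagents that add atoms: none
Why: Noyori–Ikariya asymmetric transfer hydrogenation, in which the (S,S)-TsDPEN ruthenium hydride reduces the ketone through the six-membered transition state that places ring A, the aryl group bonded to the carbonyl, under the p-cymene ligand (CH/π contact), the arrangement that gives (S)-alcohols from aryl alkyl ketones and deoxybenzoins, while the mildly acidic medium keeps the phenols protonated.

Compound list
1 | 3-chlorophenol | Oc1cccc(Cl)c1 | starting material
2 | 2-fluoro-3-methoxybenzaldehyde | COc1cccc(C=O)c1F | starting material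
3 | 2-(3-chlorophenoxy)-3-methoxybenzaldehyde | COc1cccc(C=O)c1Oc1cccc(Cl)c1 | intermediate
4 | 4-hydroxybenzyl alcohol | OCc1ccc(O)cc1 | starting material
5 | (4-hydroxybenzyl)triphenylphosphonium bromide | [Br-].Oc1ccc(C[P+](c2ccccc2)(c2ccccc2)c2ccccc2)cc1 | intermediate
6 | potassium 4-[(triphenylphosphoranylidene)methyl]phenolate (phenoxide ylide, not isolated) | [K+].[O-]c1ccc(C=P(c2ccccc2)(c2ccccc2)c2ccccc2)cc1 | intermediate
7 | 4-{2-[2-(3-chlorophenoxy)-3-methoxyphenyl]ethenyl}phenol, E/Z mixture, geometry not defined | COc1cccc(C=Cc2ccc(O)cc2)c1Oc1cccc(Cl)c1 | intermediate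
8 | 4-{2-[2-(3-chlorophenoxy)-3-methoxyphenyl]ethyl}phenol | COc1cccc(CCc2ccc(O)cc2)c1Oc1cccc(Cl)c1 | intermediate
9 | acetovanillone, 1-(4-hydroxy-3-methoxyphenyl)ethanone | CC(=O)c1ccc(O)c(OC)c1 | starting material
10 | 1-(3-bromo-4-hydroxy-5-methoxyphenyl)ethanone | CC(=O)c1cc(Br)c(O)c(OC)c1 | intermediate
11 | 1-(3-bromo-4,5-dimethoxyphenyl)ethanone | CC(=O)c1cc(Br)c(OC)c(OC)c1 | intermediate
12 | 1-[3-(4-{2-[2-(3-chlorophenoxy)-3-methoxyphenyl]ethyl}phenoxy)-4,5-dimethoxyphenyl]ethanone | CC(=O)c1cc(Oc2ccc(CCc3cccc(OC)c3Oc3cccc(Cl)c3)cc2)c(OC)c(OC)c1 | intermediate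
13 | sodium enolate of 12, sodium 1-aryl-ethen-1-olate (not isolated) | [Na+].C=C([O-])c1cc(Oc2ccc(CCc3cccc(OC)c3Oc3cccc(Cl)c3)cc2)c(OC)c(OC)c1 | intermediate
14 | macrocyclic trimethyl ether ketone: 18-membered ring made of ring A C1–C(=O)–CH2–ring D C3, ring D C1–O–ring C C2, ring C C1–CH2CH2–ring B C4 and ring B C1–O–ring A C3, with OMe at ring A C4, ring A C5 and ring C C3 | COc1cc2cc(c1OC)Oc1ccc(cc1)CCc1cccc(OC)c1Oc1cccc(c1)CC2=O | intermediate
15 | macrocyclic triphenol ketone: as 14 with OH in place of the three OMe groups | Oc1cc2cc(c1O)Oc1ccc(cc1)CCc1cccc(O)c1Oc1cccc(c1)CC2=O | intermediate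
16 | target: as 15 with (S)-CH(OH) in place of the ketone carbon | Oc1cc2cc(c1O)Oc1ccc(cc1)CCc1cccc(O)c1Oc1cccc(c1)C[C@@H]2O | target

Total step count: 10 steps.
Longest linear sequence: 7 steps (steps 1, 3, 4, 7, 8, 9, 10).

Steps most likely to fail

Step 8. The entropically costly 18-membered closure may be outrun by intermolecular arylation and aldol condensation of the alkali enolate (oligomerisation), and the arylpalladium chloride may be reduced with loss of chlorine. Fallback, setting out from 12 and coming back at 14: 12 is treated with TMSOTf and Et3N (CH2Cl2, 0 °C) to give the trimethylsilyl enol ether F1. F1 is cyclised by the fluoride-promoted palladium arylation of enol silanes (Pd(OAc)2, P(t-Bu)3, ZnF2, CsF, DMF, 85 °C, slow addition) to give 14. The nucleophile is then a neutral, preformed enolate equivalent that is released only at the metal, so strong base and aldol pathways are avoided.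

Step 10. The free catechol may chelate and inhibit the ruthenium hydride, hydride transfer to the electron-rich, para-hydroxylated ketone may be slow, and acid-promoted ionisation of the para-hydroxybenzylic carbinol may erode the enantiomeric purity. Fallback, setting out from 15 and coming back at 16: 15 is silylated (TBSCl, imidazole, DMF) to the tris(tert-butyldimethylsilyl) ether ketone F2. The same transfer hydrogenation with RuCl[(S,S)-TsDPEN](p-cymene) and HCO2H/Et3N on this masked, non-chelating ketone should give the (S)-carbinol tris-silyl ether F3. Desilylation with Bu4NF buffered with AcOH (THF, 0 °C) then releases 16 under nearly neutral conditions.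

Step 7. Coupling at the bromide flanked by a methoxy group may be slow, which lets base-mediated self-condensation of the methyl ketone and reductive debromination take over. Fallback, setting out from 11 and coming back at 12: Miyaura borylation of 11 (Pd(dppf)Cl2, B2pin2, KOAc, 1,4-dioxane, 85 °C) gives the pinacol boronate F4. Oxidative cleavage of the pinacol ester (NaIO4, NH4OAc, acetone/H2O, rt) gives the boronic acid F5. Chan–Lam–Evans etherification of F5 with phenol 8 (Cu(OAc)2, pyridine, 4 Å molecular sieves, air, CH2Cl2, rt) gives 12. Ring A thus becomes the nucleophilic partner under oxidative copper mediation at room temperature, which spares the aryl chloride and the ketone.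

Further compounds
F1 | step 8 | trimethylsilyl enol ether of 12, {[1-(3-{4-[2-(2-(3-chlorophenoxy)-3-methoxyphenyl)ethyl]phenoxy}-4,5-dimethoxyphenyl)ethenyl]oxy}trimethylsilane | C=C(O[Si](C)(C)C)c1cc(Oc2ccc(CCc3cccc(OC)c3Oc3cccc(Cl)c3)cc2)c(OC)c(OC)c1
F2 | step 10 | tris(tert-butyldimethylsilyl) ether of ketone 15 | CC(C)(C)[Si](C)(C)Oc1cc2cc(c1O[Si](C)(C)C(C)(C)C)Oc1ccc(cc1)CCc1cccc(O[Si](C)(C)C(C)(C)C)c1Oc1cccc(c1)CC2=O
F3 | step 10 | tris(tert-butyldimethylsilyl) ether of the (S)-carbinol 16 | CC(C)(C)[Si](C)(C)Oc1cc2cc(c1O[Si](C)(C)C(C)(C)C)Oc1ccc(cc1)CCc1cccc(O[Si](C)(C)C(C)(C)C)c1Oc1cccc(c1)C[C@@H]2O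
F4 | step 7 | 1-[3,4-dimethoxy-5-(4,4,5,5-tetramethyl-1,3,2-dioxaborolan-2-yl)phenyl]ethanone | CC(=O)c1cc(B2OC(C)(C)C(C)(C)O2)c(OC)c(OC)c1
F5 | step 7 | (5-acetyl-2,3-dimethoxyphenyl)boronic acid | CC(=O)c1cc(B(O)O)c(OC)c(OC)c1
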